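**Remarks on the chemistry**

- The target SMILES is read as (2R,5S,9S,10S,13R), i.e. (13R)-2β-acetoxylabd-8(17)-en-15-oic acid with the normal trans ring fusion (5α-H, 9α-H, 10β-CH3).
- Labdane numbering is used throughout; β is the face of the decalin that carries C20.
- Assumption: the C12–C15 unit is drawn from the catalogue 4-mono-tert-butyl ester of (S)-methylsuccinic acid (17), in which the two carboxyl carbons are already differentiated. This avoids a regioselection that the free diacid or its diol would require.
- Precursor 13 and cycloadduct 14 are used with the skeletons and configurations described; re-derivation of their descriptors showed nothing to correct. The carbinol carbon is R in 13 and S in 14 with no change in space, because the ranking of C1 and C3 switches when C10 becomes sp3. The silyl group on O17 is kept as tert-butyldimethylsilyl so that it can later be removed in the presence of the tert-butyldiphenylsilyl ether on O15.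

## Structural features

The target is a trans-decalin (ring A: C1–C5 and C10; ring B: C5–C10) with a gem-dimethyl group at C4, an angular methyl (C20) on the quaternary C10, an exocyclic C8=C17 methylene, and a five-carbon chain on C9 that carries a methyl-bearing stereocentre at C13 and ends in the C15 acid. C5, C10 and C9 are contiguous. C2 carries an axial β-acetate that is 1,3 to C10 and lies between the two syn-axial methyl groups C19 and C20. C13 is separated from the ring stereocentres by two methylenes and cannot be set by relay, so it has to come from the chiral pool. The fragile groups are the 8(17)-alkene (acid moves it into the ring), the acetate (base, hydride, organometallics) and the free acid; all three are unveiled late. The real difficulty is the quaternary C10 in the right absolute sense together with its neighbours C5 and C9, and the axial 2β-oxygen, which is the less stable epimer and cannot be reached by displacement. The key step exploits the fact that O2 lies three bonds from C10 (O2–C2–C1–C10): an ynoate on a 2α-oxygen, whose carbonyl carbon is the future C11, can reach across the α face of ring A and deliver C9 to C10 and C8 to C7 of a C10=C5–C6=C7 diene. The 2α-oxygen needed for this tether is epimeric with the target and is corrected afterwards through the C2 ketone.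

## Logic of the disconnections

**33 ⇒ 32 ⇒ 31.** No skeletal bond is cut; the C15 carboxyl is taken back to a primary alcohol and then to its silyl ether. A free acid would not survive the organomagnesium, hydride and Mitsunobu chemistry. The gain is a chain that travels through the route as a robust ether. The demand is a final oxidation that spares the 8(17)-alkene and the acetate.

**31 ⇒ 28.** The C9–H bond is removed and a C17–O bond restored, which moves the alkene from C8=C17 into the ring as C8=C9. The tetrasubstituted alkene with an oxygen on C17 is what a cycloaddition of an oxygenated alkyne leaves behind. C9 stops being a stereocentre and the sensitive exocyclic alkene is replaced by an inert one. The forward transposition must place hydrogen on the α face of C9.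

**28 ⇒ 27 ⇒ 26 ⇒ 25 ⇒ 24.** The C2–O acetyl bond is cut to 26, whose axial hydroxyl is traced through ketone 25 to the epimeric alcohol 24. The 2β-oxygen is best made by hydride addition from the open α face, and a 2α-oxygen is what the earlier chemistry requires. This links the target to a 2α-ol. The demand is a face-selective ketone reduction.

**24 ⇒ 23.** The C5–H bond is removed to give the C5=C6 alkene, the footprint of the diene. C5 ceases to be a stereocentre. The forward hydrogenation must add from the α face and leave C8=C9 alone.

**23 ⇒ 16 + 22 (22 from 21).** The C11–C12 bond is cut. C11 is allylic, and C13 lies too far from the ring to be controlled, so it is bought. The molecule falls into a ring part and a small chiral chain. The coupling must occur at C11 without allylic shift and in the presence of the C2 hydroxyl.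

**21 ⇒ 20 ⇒ 19 ⇒ 18 ⇒ 17.** Only functional groups change; C13 comes unchanged from 17. The demand is that the two chain ends stay differentiated at every stage.

**16 ⇒ 15 ⇒ 14.** The C11–Br bond goes back to C11–OH, and the C11–O2 acyl bond is re-formed. Tying C11 to O2 creates the retron of the key step. The gain is the compact tricycle 14. The forward steps must reduce the lactone without touching the alkenes and activate only the allylic hydroxyl.

**14 ⇒ 13.** The C9–C10 and C7–C8 bonds are cut in a retro-[4+2] sense. Ring B and the lactone ring open together and C10 ceases to be a stereocentre. Two rings, two skeletal bonds and the quaternary centre are traded for a monocyclic ester. The forward reaction must take place on the face of C10 that carries O2.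

**13 ⇒ 8 + 12.** The acyl C11–O2 bond is cut. This separates the ring A dienol from a four-carbon acid that carries C8, C9, C11 and C17. The esterification must retain the configuration of the carbinol carbon.

**12 ⇒ 10 ⇒ 9.** The C9–C11 bond is cut (carboxylation of an acetylide) and the O–Si bond is removed. The acid reduces to a three-carbon alcohol.

**8 ⇒ 7 ⇒ 6 ⇒ 4 ⇒ 3 ⇒ 1.** The C5–C6 bond is cut (vinyl cross-coupling), the enol triflate goes back to a ketone, and the carbinol centre goes back to an enzymatic carbonyl reduction. Ring A with its only stereocentre comes from an achiral dione. The enol triflate must form toward the single α-CH.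

## Other disconnections considered

**Alternative 1:** The cut is C5–C6 and C9–C10 on an intact ring A enone, 2,4,4-trimethylcyclohex-2-en-1-one A1 (carbonyl at C1).
- Forward key step: a phosphoramidite–Cu(OTf)2 catalyst adds a vinyl Grignard reagent to C5, and the C10 enolate is alkylated in the same flask by a methallyl halide trans to the vinyl group, giving A2.
- In its favour: two C–C bonds and both ring-fusion centres are set in one catalytic, enantioselective operation from an achiral enone. C5 is fixed by C–C bond formation, which is better than the chosen plan, where C5 depends on hydrogenating a hindered alkene.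
- Against it here: C5 of A1 is neopentyl and the α carbon is substituted, so the conjugate addition is demanding, and catalytic asymmetric additions of alkenyl Grignard reagents are less general than those of alkyl reagents.
- Further against it: A2 has its oxygen at C1, not C2, so a carbonyl transposition is needed. Metathesis of the two arms would join C6 to C8 and close a five-membered ring, so C7–C8 needs extra redox work. C9 is a plain methylene with no handle for the chain or its configuration.
- Comparison: A2 holds ring A and two stereocentres. 14 holds both rings, C10, C11 and an oxygenated C17 at the right carbons, and an oxygen at C2. The alternative relies on catalyst control on a difficult substrate; the chosen step relies on substrate control through a tether. The count to the target should be clearly higher for the alternative.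

**Alternative 2:** The cut is C10–C20, traced to the (bromomethyl)dimethylsilyl ether A3 of a 5(10)-octalin-2β-ol that already carries ring B and the chain.
- Forward key step: Bu3SnH and a radical initiator generate the α-silyl radical, which adds 6-exo-trig to C10; the C5 radical is then reduced, giving siloxane A4.
- In its favour: it uses the same proximity of O2 to C10 as the chosen plan, but with the oxygen already β as in the target, so no inversion at C2 is needed. On this point it is better than the chosen plan. It also sets C5 in the same step, and the reaction class is known.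
- Against it here: addition to a fully substituted alkene carbon competes with direct reduction of the radical and with 7-endo closure. The face of hydrogen transfer to C5 is not assured. A tin reagent is needed.
- Further against it: A3 must already contain C9 and C13 in the right relation to C2 across a tetrasubstituted alkene, which the alternative does not solve. A4 still needs protodesilylation, ketal removal and methylenation of a hindered ketone.
- Comparison: equal in the idea of oxygen-tethered delivery to C10 and better by one stereocentre in the key step. It makes only one skeletal bond, late in a linear sequence, so the risk is concentrated near the end and step economy is poorer overall.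

**Alternative 3:** The cut is C5–C10 inside ring A, traced to a 6-alkenyl δ-lactone.
- Forward key step: the silyl ketene acetal (LiN(i-Pr)2 and Me3SiCl, then heat) rearranges through a boat (Ireland–Claisen) and contracts the lactone to the cyclohexene acid A5.
- In its favour: the bond between the two most congested carbons is made by a sigmatropic shift, which tolerates crowding. C5 and C10 are set together by transfer from one carbinol centre. C5 is set directly, which is better than the chosen plan. The acid and the masked ketone are placed for a later ring B closure.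
- Against it here: it needs an exclusive boat transition state and a geometrically pure trisubstituted alkene. The C2 oxygen is the one that leaves, so C2 must be re-oxygenated through the C1=C2 alkene with regio- and face control. Ring B, C9, C17 and the chain all remain to be built.
- Comparison: both plans use a substrate-controlled pericyclic step. On C2 the alternative is at best equal, since an adjustment is needed either way. A5 is a ring A fragment only, so the route to the target should be longer.

Key step: step 9

## Route

**Step 1**
Reactants: 1 ketoisophorone (2,6,6-trimethylcyclohex-2-ene-1,4-dione)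
Product: 3 (4R,6R)-4-hydroxy-2,2,6-trimethylcyclohexan-1-one, via (6R)-levodione 2 (not isolated)
Conditions: old yellow enzyme (OYE2), then levodione reductase; NADH/NADPH (cat.), glucose dehydrogenase, D-glucose, KH2PO4/K2HPO4 buffer pH 7, 30 °C, one pot
Reagents that add atoms: none
Why: Ene-reductase reduction of the electron-poor C=C followed by carbonyl-reductase reduction of the unhindered C4 ketone, both established for this substrate; the enzyme sets the (4R) carbinol centre (later C2), and the C6 centre is erased in step 3.

**Step 2**
Reactants: 3 (4R,6R)-4-hydroxy-2,2,6-trimethylcyclohexan-1-one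
Product: 4 (4R,6R)-4-[(tert-butyldimethylsilyl)oxy]-2,2,6-trimethylcyclohexan-1-one
Conditions: TBSCl, imidazole, DMF, rt
Reagents that add atoms: tert-butyldimethylsilyl chloride, CC(C)(C)[Si](C)(C)Cl
Why: Standard silylation of a secondary alcohol; the hindered ketone does not react and no stereocentre is touched.

**Step 3**
Reactants: 4 (4R,6R)-4-[(tert-butyldimethylsilyl)oxy]-2,2,6-trimethylcyclohexan-1-one
Product: 6 (4R)-4-[(tert-butyldimethylsilyl)oxy]-2,6,6-trimethylcyclohex-1-en-1-yl trifluoromethanesulfonate, via lithium enolate 5 (not isolated)
Conditions: LiN(i-Pr)2, THF, −78 → 0 °C; PhNTf2, −78 °C → rt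
Reagents that add atoms: N-phenylbis(trifluoromethanesulfonimide), O=S(=O)(N(c1ccccc1)S(=O)(=O)C(F)(F)F)C(F)(F)F
Why: Enolisation can occur only at C6, the single α-CH, so one enolate forms and O-triflation gives the tetrasubstituted enol triflate; the silyloxy carbon is not involved.

**Step 4**
Reactants: 6 (4R)-4-[(tert-butyldimethylsilyl)oxy]-2,6,6-trimethylcyclohex-1-en-1-yl trifluoromethanesulfonate
Product: 7 tert-butyldimethyl{[(1R)-3,5,5-trimethyl-4-vinylcyclohex-3-en-1-yl]oxy}silane
Conditions: CH2=CH–B(pin), Pd(PPh3)4 (5 mol%), K3PO4, dioxane/H2O, 80 °C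
Reagents that add atoms: 4,4,5,5-tetramethyl-2-vinyl-1,3,2-dioxaborolane, C=CB1OC(C)(C)C(C)(C)O1
Why: Suzuki–Miyaura coupling of an alkenyl triflate with a vinylboronate; zerovalent palladium inserts into the C–OTf bond despite the flanking quaternary carbon, and the diene forms without touching the stereocentre.

**Step 5**
Reactants: 7 tert-butyldimethyl{[(1R)-3,5,5-trimethyl-4-vinylcyclohex-3-en-1-yl]oxy}silane
Product: 8 (1R)-3,5,5-trimethyl-4-vinylcyclohex-3-en-1-ol
Conditions: Bu4NF, THF, rt
Reagents that add atoms: none
Why: Fluoride cleaves the Si–O bond and frees the secondary alcohol for acylation; the diene is inert to these conditions.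

**Step 6**
Reactants: 9 propargyl alcohol
Product: 10 tert-butyldimethyl(prop-2-yn-1-yloxy)silane
Conditions: TBSCl, imidazole, CH2Cl2, 0 °C → rt
Reagents that add atoms: tert-butyldimethylsilyl chloride, CC(C)(C)[Si](C)(C)Cl
Why: Standard silylation of a primary alcohol.

**Step 7**
Reactants: 10 tert-butyldimethyl(prop-2-yn-1-yloxy)silane
Product: 12 4-[(tert-butyldimethylsilyl)oxy]but-2-ynoic acid, via lithium acetylide 11 (not isolated)
Conditions: n-BuLi, THF, −78 °C; CO2, −78 → 0 °C; 1 M HCl to pH 3 at 0 °C
Reagents that add atoms: carbon dioxide, O=C=O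
Why: Deprotonation of the terminal alkyne and carboxylation of the acetylide; the cold, brief acidification keeps the silyl ether.

**Step 8**
Reactants: 8 (1R)-3,5,5-trimethyl-4-vinylcyclohex-3-en-1-ol; 12 4-[(tert-butyldimethylsilyl)oxy]but-2-ynoic acid
Product: 13 (1R)-3,5,5-trimethyl-4-vinylcyclohex-3-en-1-yl 4-[(tert-butyldimethylsilyl)oxy]but-2-ynoate
Conditions: DCC, DMAP (10 mol%), CH2Cl2, −20 → 0 °C
Reagents that add atoms: none
Why: Steglich esterification with retention, because the C–O bond of 8 is not broken; low temperature and only catalytic DMAP limit conjugate addition to the ynoate.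

**Step 9**
Reactants: 13 (1R)-3,5,5-trimethyl-4-vinylcyclohex-3-en-1-yl 4-[(tert-butyldimethylsilyl)oxy]but-2-ynoate
Product: 14 (2S,10S)-17-[(tert-butyldimethylsilyl)oxy]-12,13,14,15,16-pentanorlabda-5,8-dien-11,2α-olide (tricyclic dienyl lactone; O2–C11 lactone bridge; C5=C6 and C8=C9 alkenes; C20 β)
Conditions: o-xylene (0.02 M), BHT (cat.), 150 °C, sealed tube
Reagents that add atoms: none
Why: A thermal, concerted, suprafacial [4+2] cycloaddition joins the s-cis C10=C5–C6=C7 diene to the C8≡C9 alkyne of the tethered ynoate; the closest known reactions are thermal intramolecular Diels–Alder reactions of dienyl alkynoates and the intermolecular addition of acetylenic esters to 2,6,6-trimethyl-1-vinylcyclohexene. Ring B is the cycloadduct ring (C9–C10 and C7–C8 form together), obtained as a 1,4-cyclohexadiene with C5=C6 and C8=C9. The δ-lactone ring closes in the same event because the four-atom tether C1–C2–O–C11 links the diene terminus C10 to the dienophile carbon C9, a six-membered 1,3-diaxial bridge across ring A. The only new stereocentre, C10, is controlled by C2: the ynoate can reach C10 only on the face of ring A that carries O2, so C9 enters cis to O2 and C20 ends trans to it, which is the natural configuration. The regiochemistry (C9 to C10, C8 to C7) is fixed by the tether length and agrees with the electronic preference, since the β carbon of the ynoate bonds to the unsubstituted terminus C7. The cost is that the ester must adopt its less stable s-cis form and ring A a half-chair with axial O2, hence the temperature; high dilution and a radical inhibitor suppress intermolecular addition and polymerisation. No endo/exo question arises because both dienophile carbons stay sp2.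

**Step 10**
Reactants: 14 tricyclic dienyl lactone
Product: 15 (2S,10S)-17-[(tert-butyldimethylsilyl)oxy]-12,13,14,15,16-pentanorlabda-5,8-diene-2α,11-diol
Conditions: i-Bu2AlH (3 equiv), CH2Cl2, −78 → 0 °C; aq. KNaC4H4O6
Reagents that add atoms: none
Why: 1,2-Reduction of the lactone by two hydride transfers (lactone to lactol aluminate to diol); the tetrasubstituted conjugated alkene is not reduced and the silyl ether is stable.

**Step 11**
Reactants: 15 2α,11-diol
Product: 16 (2S,10S)-11-bromo-17-[(tert-butyldimethylsilyl)oxy]-12,13,14,15,16-pentanorlabda-5,8-dien-2α-ol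
Conditions: NBS, Me2S, CH2Cl2 (complex preformed at 0 °C), −20 → 0 °C; used without chromatography
Reagents that add atoms: N-bromosuccinimide, O=C1CCC(=O)N1Br
Why: Corey–Kim halogenation: the sulfonium complex converts the allylic alcohol into the bromide under neutral conditions, while the saturated secondary alcohol only forms a reversible alkoxysulfonium salt and is recovered on work-up.

**Step 12**
Reactants: 17 (2S)-4-tert-butoxy-2-methyl-4-oxobutanoic acid
Product: 18 tert-butyl (3S)-4-hydroxy-3-methylbutanoate
Conditions: BH3·SMe2, THF, 0 °C → rt; MeOH quench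
Reagents that add atoms: none
Why: Borane reduces a free carboxylic acid much faster than an ester, so only the carbon that becomes C12 is reduced; the stereocentre is not enolised under these conditions.

**Step 13**
Reactants: 18 tert-butyl (3S)-4-hydroxy-3-methylbutanoate
Product: 19 tert-butyl (3S)-4-bromo-3-methylbutanoate
Conditions: CBr4, PPh3, CH2Cl2, 0 °C
Reagents that add atoms: carbon tetrabromide, BrC(Br)(Br)Br
Why: Appel bromination of a primary alcohol; substitution occurs at the CH2 carbon, so the adjacent stereocentre is unaffected.

**Step 14**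
Reactants: 19 tert-butyl (3S)-4-bromo-3-methylbutanoate
Product: 20 (3S)-4-bromo-3-methylbutan-1-ol
Conditions: i-Bu2AlH (2.5 equiv), CH2Cl2, −78 → 0 °C; aq. KNaC4H4O6; used at once
Reagents that add atoms: none
Why: Ester reduction to the primary alcohol by an aluminium hydride that leaves the alkyl bromide alone; the bromo alcohol is silylated directly because it can slowly close to a tetrahydrofuran.

**Step 15**
Reactants: 20 (3S)-4-bromo-3-methylbutan-1-ol
Product: 21 {[(3S)-4-bromo-3-methylbutyl]oxy}(tert-butyl)diphenylsilane
Conditions: TBDPSCl, imidazole, CH2Cl2, 0 °C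
Reagents that add atoms: tert-butyl(chloro)diphenylsilane, CC(C)(C)[Si](Cl)(c1ccccc1)c1ccccc1
Why: Standard silylation; the bulky silyl ether is stable to Grignard formation, hydrogenation, oxidation and hydride, and survives the later removal of the silyl group on O17.

**Step 16**
Reactants: 16 11-bromo-2α-ol; 21 {[(3S)-4-bromo-3-methylbutyl]oxy}(tert-butyl)diphenylsilane
Product: 23 (13R)-17-[(tert-butyldimethylsilyl)oxy]-15-[(tert-butyldiphenylsilyl)oxy]labda-5,8-dien-2α-ol, via Grignard reagent 22 (not isolated)
Conditions: 21 (2.6 equiv), Mg, BrCH2CH2Br (cat.), THF, 40 °C; then Li2CuCl4 (5 mol%), 16, THF, −78 → −20 °C; aq. NH4Cl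
Reagents that add atoms: none
Why: Kochi-type Li2CuCl4-catalysed coupling of a primary alkyl Grignard reagent with a primary allylic bromide, which favours direct substitution at C11 because the γ carbon C8 is fully substituted. The first equivalent of 22 deprotonates the C2 hydroxyl, and the resulting magnesium alkoxide is too poor a nucleophile at low temperature to displace the bromide; C13 is carried unchanged.

**Step 17**
Reactants: 23 labda-5,8-dien-2α-ol
Product: 24 (13R)-17-[(tert-butyldimethylsilyl)oxy]-15-[(tert-butyldiphenylsilyl)oxy]-5α-labd-8-en-2α-ol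
Conditions: H2 (1 atm), 10% Pd/C, EtOAc, rt
Reagents that add atoms: none
Why: Heterogeneous hydrogenation adds H2 to the α face of the trisubstituted C5=C6 alkene, because the β face is shielded by C20 and the 4β-methyl; this gives the trans ring fusion, as with Δ5-steroids and the related drimane diene esters. The tetrasubstituted C8=C9 alkene is not reduced.

**Step 18**
Reactants: 24 5α-labd-8-en-2α-ol
Product: 25 (13R)-17-[(tert-butyldimethylsilyl)oxy]-15-[(tert-butyldiphenylsilyl)oxy]-5α-labd-8-en-2-one
Conditions: Dess–Martin periodinane, pyridine, CH2Cl2, 0 °C → rt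
Reagents that add atoms: none
Why: Mild periodinane oxidation of the only free hydroxyl; both α carbons are methylenes next to quaternary centres, so nothing can epimerise.

**Step 19**
Reactants: 25 5α-labd-8-en-2-one
Product: 26 (13R)-17-[(tert-butyldimethylsilyl)oxy]-15-[(tert-butyldiphenylsilyl)oxy]-5α-labd-8-en-2β-ol
Conditions: NaBH4, MeOH/THF, 0 °C
Reagents that add atoms: none
Why: Hydride attacks from the α (equatorial) side because the axial β trajectory is blocked by the two syn-axial methyl groups C19 and C20, giving the axial 2β-alcohol; this is the known behaviour of 2-oxosteroids and 2-oxo-4,4,10-trimethyl-trans-decalins.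

**Step 20**
Reactants: 26 5α-labd-8-en-2β-ol
Product: 27 (13R)-17-[(tert-butyldimethylsilyl)oxy]-15-[(tert-butyldiphenylsilyl)oxy]-5α-labd-8-en-2β-yl acetate
Conditions: Ac2O, DMAP, pyridine, rt → 40 °C
Reagents that add atoms: acetic anhydride, CC(=O)OC(C)=O
Why: DMAP-catalysed acylation, which also works on a hindered axial alcohol; configuration at C2 is retained.

**Step 21**
Reactants: 27 2β-acetate with both silyl ethers
Product: 28 (13R)-15-[(tert-butyldiphenylsilyl)oxy]-17-hydroxy-5α-labd-8-en-2β-yl acetate
Conditions: HF·pyridine, pyridine, THF, 0 °C → rt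
Reagents that add atoms: none
Why: Buffered fluoride cleaves the primary allylic tert-butyldimethylsilyl ether much faster than the tert-butyldiphenylsilyl ether and does not affect the acetate.

**Step 22**
Reactants: 28 17-hydroxy-5α-labd-8-en-2β-yl acetate
Product: 31 (13R)-15-[(tert-butyldiphenylsilyl)oxy]labd-8(17)-en-2β-yl acetate (5α-H; 9α-H), via N-allyl sulfonylhydrazide 29 (not isolated), via allylic diazene 30 (not isolated)
Conditions: 2-O2NC6H4SO2NHNH2, PPh3, DEAD, THF, −30 °C; then 23 °C
Reagents that add atoms: none
Why: Myers reductive transposition: Mitsunobu N-alkylation of the sulfonylhydrazide, loss of sulfinic acid on warming, then a retro-ene loss of N2 from the allylic diazene, which moves the alkene to C8=C17 and delivers hydrogen to C9. Hydrogen arrives axially on the α face, anti to C20, so C9 is 9α-H with the chain equatorial.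

**Step 23**
Reactants: 31 15-silyloxy-labd-8(17)-en-2β-yl acetate
Product: 32 (13R)-15-hydroxylabd-8(17)-en-2β-yl acetate
Conditions: Bu4NF, AcOH, THF, rt
Reagents that add atoms: none
Why: Fluoride-mediated cleavage of the silyl ether; buffering with acetic acid protects the acetate from basic fluoride.

**Step 24**
Reactants: 32 (13R)-15-hydroxylabd-8(17)-en-2β-yl acetate
Product: 33 (13R)-2β-acetoxylabd-8(17)-en-15-oic acid, (2R,5S,9S,10S,13R)
Conditions: TEMPO (20 mol%), PhI(OAc)2 (2.5 equiv), MeCN/H2O 1:1, rt
Reagents that add atoms: water, O
Why: Oxoammonium oxidation of the primary alcohol through the aldehyde hydrate to the acid; the 1,1-disubstituted alkene and the acetate are tolerated, and C13 is not α to the new carboxyl.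

## Compound list

1 | ketoisophorone (2,6,6-trimethylcyclohex-2-ene-1,4-dione) | CC1=CC(=O)CC(C)(C)C1=O | starting material
2 | (6R)-2,2,6-trimethylcyclohexane-1,4-dione ((6R)-levodione) | O=C1C(C)(C)CC(=O)C[C@H]1C | intermediate
3 | (4R,6R)-4-hydroxy-2,2,6-trimethylcyclohexan-1-one | O=C1C(C)(C)C[C@H](O)C[C@H]1C | intermediate
4 | (4R,6R)-4-[(tert-butyldimethylsilyl)oxy]-2,2,6-trimethylcyclohexan-1-one | O=C1C(C)(C)C[C@H](O[Si](C)(C)C(C)(C)C)C[C@H]1C | intermediate
5 | lithium (4R)-4-[(tert-butyldimethylsilyl)oxy]-2,6,6-trimethylcyclohex-1-en-1-olate | [Li]OC1=C(C)C[C@@H](O[Si](C)(C)C(C)(C)C)CC1(C)C | intermediate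
6 | (4R)-4-[(tert-butyldimethylsilyl)oxy]-2,6,6-trimethylcyclohex-1-en-1-yl trifluoromethanesulfonate | O=S(=O)(OC1=C(C)C[C@@H](O[Si](C)(C)C(C)(C)C)CC1(C)C)C(F)(F)F | intermediate
7 | tert-butyldimethyl{[(1R)-3,5,5-trimethyl-4-vinylcyclohex-3-en-1-yl]oxy}silane | C=CC1=C(C)C[C@@H](O[Si](C)(C)C(C)(C)C)CC1(C)C | intermediate
8 | (1R)-3,5,5-trimethyl-4-vinylcyclohex-3-en-1-ol | C=CC1=C(C)C[C@@H](O)CC1(C)C | intermediate
9 | propargyl alcohol | C#CCO | starting material
10 | tert-butyldimethyl(prop-2-yn-1-yloxy)silane | C#CCO[Si](C)(C)C(C)(C)C | intermediate
11 | lithium acetylide of 10 | [Li]C#CCO[Si](C)(C)C(C)(C)C | intermediate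
12 | 4-[(tert-butyldimethylsilyl)oxy]but-2-ynoic acid | OC(=O)C#CCO[Si](C)(C)C(C)(C)C | intermediate
13 | (1R)-3,5,5-trimethyl-4-vinylcyclohex-3-en-1-yl 4-[(tert-butyldimethylsilyl)oxy]but-2-ynoate | C=CC1=C(C)C[C@@H](OC(=O)C#CCO[Si](C)(C)C(C)(C)C)CC1(C)C | intermediate
14 | (2S,10S)-17-[(tert-butyldimethylsilyl)oxy]-12,13,14,15,16-pentanorlabda-5,8-dien-11,2α-olide | CC(C)(C)[Si](C)(C)OCC1=C2C(=O)O[C@H]3CC(C)(C)C(=CC1)[C@]2(C)C3 | intermediate
15 | (2S,10S)-17-[(tert-butyldimethylsilyl)oxy]-12,13,14,15,16-pentanorlabda-5,8-diene-2α,11-diol | CC(C)(C)[Si](C)(C)OCC1=C(CO)[C@@]2(C)C[C@@H](O)CC(C)(C)C2=CC1 | intermediate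
16 | (2S,10S)-11-bromo-17-[(tert-butyldimethylsilyl)oxy]-12,13,14,15,16-pentanorlabda-5,8-dien-2α-ol | CC(C)(C)[Si](C)(C)OCC1=C(CBr)[C@@]2(C)C[C@@H](O)CC(C)(C)C2=CC1 | intermediate
17 | (2S)-4-tert-butoxy-2-methyl-4-oxobutanoic acid | OC(=O)[C@@H](C)CC(=O)OC(C)(C)C | starting material
18 | tert-butyl (3S)-4-hydroxy-3-methylbutanoate | OC[C@@H](C)CC(=O)OC(C)(C)C | intermediate
19 | tert-butyl (3S)-4-bromo-3-methylbutanoate | BrC[C@@H](C)CC(=O)OC(C)(C)C | intermediate
20 | (3S)-4-bromo-3-methylbutan-1-ol | BrC[C@@H](C)CCO | intermediate
21 | {[(3S)-4-bromo-3-methylbutyl]oxy}(tert-butyl)diphenylsilane | BrC[C@@H](C)CCO[Si](c1ccccc1)(c1ccccc1)C(C)(C)C | intermediate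
22 | {(2S)-4-[(tert-butyldiphenylsilyl)oxy]-2-methylbutyl}magnesium bromide | Br[Mg]C[C@@H](C)CCO[Si](c1ccccc1)(c1ccccc1)C(C)(C)C | intermediate
23 | (13R)-17-[(tert-butyldimethylsilyl)oxy]-15-[(tert-butyldiphenylsilyl)oxy]labda-5,8-dien-2α-ol (C20 β) | CC(C)(C)[Si](C)(C)OCC1=C(CC[C@@H](C)CCO[Si](c2ccccc2)(c2ccccc2)C(C)(C)C)[C@@]3(C)C[C@@H](O)CC(C)(C)C3=CC1 | intermediate
24 | (13R)-17-[(tert-butyldimethylsilyl)oxy]-15-[(tert-butyldiphenylsilyl)oxy]-5α-labd-8-en-2α-ol | CC(C)(C)[Si](C)(C)OCC1=C(CC[C@@H](C)CCO[Si](c2ccccc2)(c2ccccc2)C(C)(C)C)[C@@]3(C)C[C@@H](O)CC(C)(C)[C@@H]3CC1 | intermediate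
25 | (13R)-17-[(tert-butyldimethylsilyl)oxy]-15-[(tert-butyldiphenylsilyl)oxy]-5α-labd-8-en-2-one | CC(C)(C)[Si](C)(C)OCC1=C(CC[C@@H](C)CCO[Si](c2ccccc2)(c2ccccc2)C(C)(C)C)[C@@]3(C)CC(=O)CC(C)(C)[C@@H]3CC1 | intermediate
26 | (13R)-17-[(tert-butyldimethylsilyl)oxy]-15-[(tert-butyldiphenylsilyl)oxy]-5α-labd-8-en-2β-ol | CC(C)(C)[Si](C)(C)OCC1=C(CC[C@@H](C)CCO[Si](c2ccccc2)(c2ccccc2)C(C)(C)C)[C@@]3(C)C[C@H](O)CC(C)(C)[C@@H]3CC1 | intermediate
27 | (13R)-17-[(tert-butyldimethylsilyl)oxy]-15-[(tert-butyldiphenylsilyl)oxy]-5α-labd-8-en-2β-yl acetate | CC(C)(C)[Si](C)(C)OCC1=C(CC[C@@H](C)CCO[Si](c2ccccc2)(c2ccccc2)C(C)(C)C)[C@@]3(C)C[C@H](OC(C)=O)CC(C)(C)[C@@H]3CC1 | intermediate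
28 | (13R)-15-[(tert-butyldiphenylsilyl)oxy]-17-hydroxy-5α-labd-8-en-2β-yl acetate | OCC1=C(CC[C@@H](C)CCO[Si](c2ccccc2)(c2ccccc2)C(C)(C)C)[C@@]3(C)C[C@H](OC(C)=O)CC(C)(C)[C@@H]3CC1 | intermediate
29 | N-allyl-N-(2-nitrobenzenesulfonyl)hydrazine at C17 of 28 | NN(CC1=C(CC[C@@H](C)CCO[Si](c2ccccc2)(c2ccccc2)C(C)(C)C)[C@@]3(C)C[C@H](OC(C)=O)CC(C)(C)[C@@H]3CC1)S(=O)(=O)c1ccccc1[N+](=O)[O-] | intermediate
30 | C17 monoalkyl diazene derived from 29 | N=NCC1=C(CC[C@@H](C)CCO[Si](c2ccccc2)(c2ccccc2)C(C)(C)C)[C@@]3(C)C[C@H](OC(C)=O)CC(C)(C)[C@@H]3CC1 | intermediate
31 | (13R)-15-[(tert-butyldiphenylsilyl)oxy]labd-8(17)-en-2β-yl acetate (5α-H, 9α-H) | C=C1CC[C@H]2C(C)(C)C[C@@H](OC(C)=O)C[C@]2(C)[C@H]1CC[C@@H](C)CCO[Si](c1ccccc1)(c1ccccc1)C(C)(C)C | intermediate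
32 | (13R)-15-hydroxylabd-8(17)-en-2β-yl acetate | C=C1CC[C@H]2C(C)(C)C[C@@H](OC(C)=O)C[C@]2(C)[C@H]1CC[C@@H](C)CCO | intermediate
33 | (13R)-2β-acetoxylabd-8(17)-en-15-oic acid, (2R,5S,9S,10S,13R) | C=C1CC[C@H]2C(C)(C)C[C@@H](OC(C)=O)C[C@]2(C)[C@H]1CC[C@@H](C)CC(=O)O | target

## Step count and least certain steps

Total: 24 steps. Longest linear sequence: 18 steps (1–5, 8–11, 16–24); steps 6–7 and 12–15 are side branches.

**Step 9 (key step).** The cycloaddition may be too slow. The ester must leave its preferred s-trans form, ring A must place O2 axial, and the hindered diene must become s-cis; at the temperature this requires, a [1,5]-hydrogen shift in the diene or intermolecular addition and oligomerisation can compete. Fallback: the cycloaddition is run between two molecules and the tether is given up. It sets out from 8, and from acetylide 11, which is quenched with ClCO2Me to give methyl 4-[(tert-butyldimethylsilyl)oxy]but-2-ynoate F1. Heating 8 with F1 without solvent should give the hydroxy diene ester, methyl 17-[(tert-butyldimethylsilyl)oxy]-2α-hydroxy-12,13,14,15,16-pentanorlabda-5,8-dien-11-oate F2, together with its C10 epimer F3. Regiochemistry then rests on the electronic preference alone, and facial control is lost. After separation, F2 is reduced with i-Bu2AlH and the route is rejoined at 15.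

**Step 16.** The bromide may be lost before coupling, by ionisation or by intramolecular displacement through the C2 alkoxide (the geometry that formed the lactone also allows a cyclic ether), and the free hydroxyl consumes one equivalent of 22. Attack at C8 instead of C11 is a lesser concern. Fallback: from 16 the hydroxyl is masked under neutral conditions with N,O-bis(trimethylsilyl)acetamide as the trimethylsilyl ether of 16 F4. F4 is coupled with 22 under the same copper catalysis to the trimethylsilyl ether of 23 F5, and the silyl ether is removed with citric acid in methanol, returning to the route at 23.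

**Step 17.** Reduction of the alkene, which is neopentyl on both sides, may be slow, and the longer contact with the catalyst invites hydrogenolysis or migration at the allylic C17–O/C8=C9 unit or incomplete α-face selectivity. Fallback: from 23 to 24 by hydrogen-atom-transfer reduction (Mn(dpm)3, dpm = 2,2,6,6-tetramethylheptane-3,5-dionate; PhSiH3, t-BuOOH, i-PrOH). This replaces surface-bound syn addition by a stepwise radical path through the tertiary C5 radical, which is quenched toward the more stable trans-fused product; no new compound is involved.

**Step 22.** The Mitsunobu alkylation at the crowded allylic carbinol may lag behind decomposition of the sulfonylhydrazide, or hydrogen may be delivered to the wrong face of C9. Fallback: from 28 the allylic alcohol is converted with acetic formic anhydride and pyridine into the C17 formate of 28 F6. Pd(OAc)2 with n-Bu3P in THF then forms the π-allyl palladium formate on the open α face, which loses CO2 and transfers hydride to the more substituted allyl terminus C9. This gives the exocyclic alkene with 9α-H and rejoins the route at 31.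

## Further compounds

F1 | step 9 | methyl 4-[(tert-butyldimethylsilyl)oxy]but-2-ynoate | COC(=O)C#CCO[Si](C)(C)C(C)(C)C
F2 | step 9 | methyl 17-[(tert-butyldimethylsilyl)oxy]-2α-hydroxy-12,13,14,15,16-pentanorlabda-5,8-dien-11-oate (C20 β) | CC(C)(C)[Si](C)(C)OCC1=C(C(=O)OC)[C@@]2(C)C[C@@H](O)CC(C)(C)C2=CC1
F3 | step 9 | C10 epimer of F2 (C20 α, cis to the 2α-hydroxyl) | CC(C)(C)[Si](C)(C)OCC1=C(C(=O)OC)[C@]2(C)C[C@@H](O)CC(C)(C)C2=CC1
F4 | step 16 | trimethylsilyl ether of 16 | CC(C)(C)[Si](C)(C)OCC1=C(CBr)[C@@]2(C)C[C@@H](O[Si](C)(C)C)CC(C)(C)C2=CC1
F5 | step 16 | trimethylsilyl ether of 23 | CC(C)(C)[Si](C)(C)OCC1=C(CC[C@@H](C)CCO[Si](c2ccccc2)(c2ccccc2)C(C)(C)C)[C@@]3(C)C[C@@H](O[Si](C)(C)C)CC(C)(C)C3=CC1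
F0 | step 17 | none | none
F6 | step 22 | C17 formate of 28 | O=COCC1=C(CC[C@@H](C)CCO[Si](c2ccccc2)(c2ccccc2)C(C)(C)C)[C@@]3(C)C[C@H](OC(C)=O)CC(C)(C)[C@@H]3CC1
A1 | alternative 1 | 2,4,4-trimethylcyclohex-2-en-1-one | O=C1CCC(C)(C)C=C1C
A2 | alternative 1 | (2R,3S)-2,4,4-trimethyl-2-(2-methylprop-2-en-1-yl)-3-vinylcyclohexan-1-one | O=C1CCC(C)(C)[C@H](C=C)[C@@]1(C)CC(C)=C
A3 | alternative 2 | methyl (13R)-2β-{[(bromomethyl)dimethylsilyl]oxy}-8,8-ethylenedioxy-17,20-dinorlabd-5(10)-en-15-oate | C12(OCCO1)CCC3=C(C[C@H](O[Si](C)(C)CBr)CC3(C)C)[C@H]2CC[C@@H](C)CC(=O)OC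
A4 | alternative 2 | cyclic siloxane (O2–SiMe2–C20 bridge) of methyl (13R)-8,8-ethylenedioxy-2β-hydroxy-17-norlabdan-15-oate | C12(OCCO1)CC[C@H]3C(C)(C)C[C@@H]4C[C@]3(C[Si](C)(C)O4)[C@H]2CC[C@@H](C)CC(=O)OC
A5 | alternative 3 | (1S,2S)-2,6,6-trimethyl-2-[(2-methyl-1,3-dioxolan-2-yl)methyl]cyclohex-3-ene-1-carboxylic acid | OC(=O)[C@H]1C(C)(C)CC=C[C@]1(C)CC2(C)OCCO2
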